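**Retrosynthetic overview**

- The strategy rests on the O1–C2–C3–O4 unit of the dioxane ring plus the C3 methyl carbon. This is a three-carbon chain (C2, C3, methyl carbon) oxygenated on the adjacent carbons C2 and C3, the pattern a propargylic electrophile hands to the two hydroxyls of a catechol (ring A). Numbering: O1, C2 (ring B), C3 (methyl), O4, C4a, C5 (OMe), C6, C7 (propenyl), C8, C8a.
- Late disconnections: free ring B phenol from its silyl ether; C7 (E)-propenyl from a C7 aldehyde by Takai ethylidenation; aldehyde from the C7 methyl ester.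
- The trans C3 methyl comes from a C3 exocyclic methylene by hydrogen-atom-transfer reduction.
- Key disconnection: O4–C3 and O1–C2 are cut together, giving methyl 3,4-dihydroxy-5-methoxybenzoate and a racemic ring B propargylic carbonate. A palladium/BINAP annulation forms both bonds and sets C2.
- Ring order: rings A and B are bought; the dioxane ring is the only ring formed (step 3). The carbonate comes from syringaldehyde in two steps.

Key step: step 3

The enantiomer of BINAP that gives the 2R product is used in step 3.

**Route**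

Step 1
Reactants: 1 syringaldehyde (4-hydroxy-3,5-dimethoxybenzaldehyde)
Product: 2 4-(tert-butyldimethylsilyloxy)-3,5-dimethoxybenzaldehyde
Conditions: TBSCl, imidazole, DMF, rt
Reagents that add atoms: tert-butyldimethylsilyl chloride (TBSCl), CC(C)(C)[Si](C)(C)Cl
Why: Imidazole-promoted O-silylation (silyl ether protection) should be clean because the acidic phenol is the only nucleophilic site, and the silyl ether masks the ring B hydroxyl through the Grignard, palladium, radical, hydride and chromium steps.

Step 2
Reactants: 2 4-(tert-butyldimethylsilyloxy)-3,5-dimethoxybenzaldehyde; 3 ethynylmagnesium bromide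
Product: 5 racemic 1-[4-(tert-butyldimethylsilyloxy)-3,5-dimethoxyphenyl]prop-2-yn-1-yl methyl carbonate, via bromomagnesium propargylic alkoxide 4 (not isolated)
Conditions: HC≡CMgBr, THF, 0 °C; then ClCO2Me, 0 °C to rt
Reagents that add atoms: methyl chloroformate, COC(=O)Cl
Why: Grignard 1,2-addition of the alkynyl nucleophile to the aldehyde followed by O-acylation of the magnesium alkoxide in the same flask should give the carbonate without handling the acid-sensitive electron-rich propargylic alcohol, and the carbinol centre may be racemic because step 3 is enantioconvergent.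

Step 3
Reactants: 5 racemic 1-[4-(tert-butyldimethylsilyloxy)-3,5-dimethoxyphenyl]prop-2-yn-1-yl methyl carbonate; 6 methyl 3,4-dihydroxy-5-methoxybenzoate
Product: 7 methyl (2R)-2-[4-(tert-butyldimethylsilyloxy)-3,5-dimethoxyphenyl]-5-methoxy-3-methylidene-2,3-dihydro-1,4-benzodioxine-7-carboxylate
Conditions: Pd2(dba)3 (2.5 mol %), BINAP (6 mol %, its enantiomer chosen for the 2R configuration), THF, rt
Reagents that add atoms: none
Why: Zerovalent palladium ionises the carbonate with loss of CO2 and methoxide to an allenyl (η3-propargyl) palladium cation, and the methoxide deprotonates the more acidic O4–H of 6; the O4 phenoxide adds to the central sp carbon (O4–C3), and proton transfer to the resulting palladium carbene gives a 2-aryloxy π-allylpalladium complex whose termini are CH2 and CH(ring B). The reaction type is the known palladium-catalysed annulation of benzene-1,2-diols with propargylic carbonates to 2-alkylidene-1,4-benzodioxanes, including its chiral bisphosphine variant. The dioxane ring is closed in the 6-exo mode by outer-sphere attack of O1 on the aryl-bearing allyl terminus from the face opposite palladium (intramolecular allylic etherification), which leaves the C3=CH2 alkene exocyclic. C2 is set by the BINAP ligand alone, because the carbonate stereocentre is lost at the planar vinyl carbene and π-allyl stage and the two diastereomeric π-allyl complexes interconvert by η3–η1–η3 slippage at the CH2 terminus, so both enantiomers of 5 converge. Two selectivities are needed: O4 must react before O1, which the lower pKa of the hydroxyl para to the ester should secure, and closure must occur at C2 and not at the CH2 terminus, which is favoured by stabilisation of positive charge at the terminus carrying electron-rich ring B and by the tendency of this annulation to close at the more substituted allyl terminus.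

Step 4
Reactants: 7 methyl (2R)-2-[4-(tert-butyldimethylsilyloxy)-3,5-dimethoxyphenyl]-5-methoxy-3-methylidene-2,3-dihydro-1,4-benzodioxine-7-carboxylate
Product: 8 methyl (2R,3R)-2-[4-(tert-butyldimethylsilyloxy)-3,5-dimethoxyphenyl]-5-methoxy-3-methyl-2,3-dihydro-1,4-benzodioxine-7-carboxylate (2,3-trans)
Conditions: Mn(dpm)3 (cat.), PhSiH3, t-BuOOH, i-PrOH, rt
Reagents that add atoms: none
Why: In this metal-hydride hydrogen-atom-transfer (Mukaiyama-type) hydrogenation a manganese hydride gives a hydrogen atom to the CH2 terminus of the enol ether, and the second hydrogen atom should reach the O4-stabilised C3 radical along the axial trajectory of the half-chair that keeps the C2 aryl group equatorial, which places the methyl group equatorial and trans to the aryl group (the more stable diastereomer that stepwise radical reduction characteristically favours over the cis product of surface hydrogenation) and sets C3 as R by substrate control from C2, with ester, silyl ether and the benzylic C2–O1 bond left intact.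

Step 5
Reactants: 8 methyl (2R,3R)-2-[4-(tert-butyldimethylsilyloxy)-3,5-dimethoxyphenyl]-5-methoxy-3-methyl-2,3-dihydro-1,4-benzodioxine-7-carboxylate
Product: 9 {(2R,3R)-2-[4-(tert-butyldimethylsilyloxy)-3,5-dimethoxyphenyl]-5-methoxy-3-methyl-2,3-dihydro-1,4-benzodioxin-7-yl}methanol
Conditions: iBu2AlH, CH2Cl2, −78 to 0 °C; aq. Rochelle salt
Reagents that add atoms: none
Why: Hydride reduction of the aryl methyl ester to the benzylic alcohol with diisobutylaluminium hydride should be selective because the aryl silyl ether and the cyclic ethers are inert to the hydride at low temperature and neither stereocentre is acidic.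

Step 6
Reactants: 9 {(2R,3R)-2-[4-(tert-butyldimethylsilyloxy)-3,5-dimethoxyphenyl]-5-methoxy-3-methyl-2,3-dihydro-1,4-benzodioxin-7-yl}methanol
Product: 10 (2R,3R)-2-[4-(tert-butyldimethylsilyloxy)-3,5-dimethoxyphenyl]-5-methoxy-3-methyl-2,3-dihydro-1,4-benzodioxine-7-carbaldehyde
Conditions: MnO2, CH2Cl2, rt
Reagents that add atoms: none
Why: MnO2 oxidation is selective for the benzylic alcohol and should stop at the aryl aldehyde under neutral conditions that do not touch the C2 benzylic ether.

Step 7
Reactants: 10 (2R,3R)-2-[4-(tert-butyldimethylsilyloxy)-3,5-dimethoxyphenyl]-5-methoxy-3-methyl-2,3-dihydro-1,4-benzodioxine-7-carbaldehyde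
Product: 11 tert-butyl{2,6-dimethoxy-4-[(2R,3R)-5-methoxy-3-methyl-7-[(E)-prop-1-en-1-yl]-2,3-dihydro-1,4-benzodioxin-2-yl]phenoxy}dimethylsilane
Conditions: CrCl2, CH3CHI2, THF, rt
Reagents that add atoms: 1,1-diiodoethane, CC(I)I
Why: In the Takai–Utimoto alkylidenation the geminal dichromium reagent from 1,1-diiodoethane and CrCl2 adds to the aldehyde and eliminates to the (E)-alkene selectively, under non-basic conditions that leave C2 and C3 untouched.

Step 8
Reactants: 11 tert-butyl{2,6-dimethoxy-4-[(2R,3R)-5-methoxy-3-methyl-7-[(E)-prop-1-en-1-yl]-2,3-dihydro-1,4-benzodioxin-2-yl]phenoxy}dimethylsilane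
Product: 12 2,6-dimethoxy-4-[(2R,3R)-5-methoxy-3-methyl-7-[(E)-prop-1-en-1-yl]-2,3-dihydro-1,4-benzodioxin-2-yl]phenol (target)
Conditions: TBAF, AcOH, THF, 0 °C
Reagents that add atoms: none
Why: Fluoride-mediated cleavage of the aryl silyl ether should be fast, and the acetic acid buffer keeps the liberated phenol protonated so that no para-quinone methide opening of the C2–O1 bond can erode the C2 configuration.

**Compound list**

1 | syringaldehyde | COc1cc(C=O)cc(OC)c1O | starting material
2 | 4-(tert-butyldimethylsilyloxy)-3,5-dimethoxybenzaldehyde | COc1cc(C=O)cc(OC)c1O[Si](C)(C)C(C)(C)C | intermediate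
3 | ethynylmagnesium bromide | C#C[Mg]Br | starting material
4 | bromomagnesium 1-[4-(tert-butyldimethylsilyloxy)-3,5-dimethoxyphenyl]prop-2-yn-1-olate (racemic, not isolated) | C#CC(O[Mg]Br)c1cc(OC)c(O[Si](C)(C)C(C)(C)C)c(OC)c1 | intermediate
5 | racemic 1-[4-(tert-butyldimethylsilyloxy)-3,5-dimethoxyphenyl]prop-2-yn-1-yl methyl carbonate | C#CC(OC(=O)OC)c1cc(OC)c(O[Si](C)(C)C(C)(C)C)c(OC)c1 | intermediate
6 | methyl 3,4-dihydroxy-5-methoxybenzoate | COC(=O)c1cc(O)c(O)c(OC)c1 | starting material
7 | methyl (2R)-2-[4-(tert-butyldimethylsilyloxy)-3,5-dimethoxyphenyl]-5-methoxy-3-methylidene-2,3-dihydro-1,4-benzodioxine-7-carboxylate | COC(=O)c1cc(OC)c2c(c1)O[C@H](c1cc(OC)c(O[Si](C)(C)C(C)(C)C)c(OC)c1)C(=C)O2 | intermediate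
8 | methyl (2R,3R)-2-[4-(tert-butyldimethylsilyloxy)-3,5-dimethoxyphenyl]-5-methoxy-3-methyl-2,3-dihydro-1,4-benzodioxine-7-carboxylate | COC(=O)c1cc(OC)c2c(c1)O[C@H](c1cc(OC)c(O[Si](C)(C)C(C)(C)C)c(OC)c1)[C@@H](C)O2 | intermediate
9 | {(2R,3R)-2-[4-(tert-butyldimethylsilyloxy)-3,5-dimethoxyphenyl]-5-methoxy-3-methyl-2,3-dihydro-1,4-benzodioxin-7-yl}methanol | OCc1cc(OC)c2c(c1)O[C@H](c1cc(OC)c(O[Si](C)(C)C(C)(C)C)c(OC)c1)[C@@H](C)O2 | intermediate
10 | (2R,3R)-2-[4-(tert-butyldimethylsilyloxy)-3,5-dimethoxyphenyl]-5-methoxy-3-methyl-2,3-dihydro-1,4-benzodioxine-7-carbaldehyde | O=Cc1cc(OC)c2c(c1)O[C@H](c1cc(OC)c(O[Si](C)(C)C(C)(C)C)c(OC)c1)[C@@H](C)O2 | intermediate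
11 | tert-butyl{2,6-dimethoxy-4-[(2R,3R)-5-methoxy-3-methyl-7-[(E)-prop-1-en-1-yl]-2,3-dihydro-1,4-benzodioxin-2-yl]phenoxy}dimethylsilane | C/C=C/c1cc(OC)c2c(c1)O[C@H](c1cc(OC)c(O[Si](C)(C)C(C)(C)C)c(OC)c1)[C@@H](C)O2 | intermediate
12 | 2,6-dimethoxy-4-[(2R,3R)-5-methoxy-3-methyl-7-[(E)-prop-1-en-1-yl]-2,3-dihydro-1,4-benzodioxin-2-yl]phenol | C/C=C/c1cc(OC)c2c(c1)O[C@H](c1cc(OC)c(O)c(OC)c1)[C@@H](C)O2 | target

**Step count**

Total steps: 8. Longest linear sequence: 8 steps (from syringaldehyde 1; catechol ester 6 is used as bought).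

**Steps most likely to fail**

1. Step 3 (key annulation). What may go wrong:
- the first C–O bond forms through O1 instead of O4;
- the ring closes at the CH2 terminus, giving the achiral 3-benzylidene isomer;
- zerovalent palladium re-ionises the allylic aryl ether of the product, with loss of enantiopurity or drift to the conjugated isomer;
- ligand control is insufficient, or the silyl group is lost to phenoxide.

Fallback (chiral-pool construction of the dioxane ring with an acid-mediated closure; sets out from 6 and returns at 8, bypassing 7 and step 4). Mitsunobu etherification of the more acidic O4–H of 6 with (S)-2-hydroxy-N-methoxy-N-methylpropanamide (PPh3, DIAD, THF) should proceed with inversion to the (R)-aryloxy Weinreb amide F1. Commercial 4-bromo-2,6-dimethoxyphenol is silylated (TBSCl, imidazole) to the aryl bromide F2 and converted with magnesium in THF into the aryl Grignard reagent F3. Used in excess, with the first equivalent deprotonating O1–H, it adds to the Weinreb amide of F1 to give the α-aryloxy ketone F4. NaBH4 reduction gives the benzylic alcohol F5 as a mixture at the carbinol carbon. Catalytic acid (p-TsOH, CH2Cl2) then ionises it to the ring-B-stabilised benzylic cation, which O1 captures to close the dioxane ring to the thermodynamically preferred trans isomer 8, with C3 derived from lactate.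

2. Step 4 (radical reduction). What may go wrong:
- the second hydrogen atom is delivered anti to a pseudo-axial C2 aryl group, which would give the cis (2R,3S) isomer;
- the C3 radical undergoes β-fragmentation with cleavage of the C2–O1 bond.

Fallback (surface hydrogenation into the cis series, then thermodynamic inversion of C2; sets out from 5 and 6 and returns at 8). Step 3 is run with BINAP of the handedness that gives the (2S)-methylidene ester F6. Hydrogenation (H2, Rh/Al2O3, EtOAc) should add hydrogen to the face away from the aryl group and give the cis (2S,3R) ester F7, in which C3 already has the target configuration. Buffered TBAF frees the cis phenol F8. Warming with K2CO3 in DMF opens the C2–O1 bond to the para-quinone methide, and reclosure by O1 should equilibrate C2 towards the trans (2R,3R) phenol F9; any cis material is recycled. Resilylation (TBSCl, imidazole, DMF) gives 8.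

3. Step 7 (ethylidenation). What may go wrong: slow or incomplete alkylidenation of the electron-rich aryl aldehyde, and incomplete E selectivity.

Fallback (Wittig olefination, then catalytic alkene isomerisation; sets out from 10 and returns at 11). Ethylidenetriphenylphosphorane (from EtPPh3Br and KHMDS, THF, −78 °C to rt) should convert 10 mainly into the (Z)-propenyl compound F10. PdCl2(MeCN)2 (cat., CH2Cl2, rt) then isomerises it to the more stable (E)-propenyl compound 11.

**Further compounds**

F1 | step 3 | methyl 3-hydroxy-5-methoxy-4-{[(2R)-1-[methoxy(methyl)amino]-1-oxopropan-2-yl]oxy}benzoate | COC(=O)c1cc(O)c(O[C@H](C)C(=O)N(C)OC)c(OC)c1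
F2 | step 3 | (4-bromo-2,6-dimethoxyphenoxy)(tert-butyl)dimethylsilane | COc1cc(Br)cc(OC)c1O[Si](C)(C)C(C)(C)C
F3 | step 3 | 4-(tert-butyldimethylsilyloxy)-3,5-dimethoxyphenylmagnesium bromide | COc1cc([Mg]Br)cc(OC)c1O[Si](C)(C)C(C)(C)C
F4 | step 3 | methyl 4-{[(2R)-1-[4-(tert-butyldimethylsilyloxy)-3,5-dimethoxyphenyl]-1-oxopropan-2-yl]oxy}-3-hydroxy-5-methoxybenzoate | COC(=O)c1cc(O)c(O[C@H](C)C(=O)c2cc(OC)c(O[Si](C)(C)C(C)(C)C)c(OC)c2)c(OC)c1
F5 | step 3 | methyl 4-{[(2R)-1-[4-(tert-butyldimethylsilyloxy)-3,5-dimethoxyphenyl]-1-hydroxypropan-2-yl]oxy}-3-hydroxy-5-methoxybenzoate (mixture at the carbinol carbon) | COC(=O)c1cc(O)c(O[C@H](C)C(O)c2cc(OC)c(O[Si](C)(C)C(C)(C)C)c(OC)c2)c(OC)c1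
F6 | step 4 | methyl (2S)-2-[4-(tert-butyldimethylsilyloxy)-3,5-dimethoxyphenyl]-5-methoxy-3-methylidene-2,3-dihydro-1,4-benzodioxine-7-carboxylate | COC(=O)c1cc(OC)c2c(c1)O[C@@H](c1cc(OC)c(O[Si](C)(C)C(C)(C)C)c(OC)c1)C(=C)O2
F7 | step 4 | methyl (2S,3R)-2-[4-(tert-butyldimethylsilyloxy)-3,5-dimethoxyphenyl]-5-methoxy-3-methyl-2,3-dihydro-1,4-benzodioxine-7-carboxylate (2,3-cis) | COC(=O)c1cc(OC)c2c(c1)O[C@@H](c1cc(OC)c(O[Si](C)(C)C(C)(C)C)c(OC)c1)[C@@H](C)O2
F8 | step 4 | methyl (2S,3R)-2-(4-hydroxy-3,5-dimethoxyphenyl)-5-methoxy-3-methyl-2,3-dihydro-1,4-benzodioxine-7-carboxylate (2,3-cis) | COC(=O)c1cc(OC)c2c(c1)O[C@@H](c1cc(OC)c(O)c(OC)c1)[C@@H](C)O2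
F9 | step 4 | methyl (2R,3R)-2-(4-hydroxy-3,5-dimethoxyphenyl)-5-methoxy-3-methyl-2,3-dihydro-1,4-benzodioxine-7-carboxylate (2,3-trans) | COC(=O)c1cc(OC)c2c(c1)O[C@H](c1cc(OC)c(O)c(OC)c1)[C@@H](C)O2
F10 | step 7 | tert-butyl{2,6-dimethoxy-4-[(2R,3R)-5-methoxy-3-methyl-7-[(Z)-prop-1-en-1-yl]-2,3-dihydro-1,4-benzodioxin-2-yl]phenoxy}dimethylsilane | C/C=C\c1cc(OC)c2c(c1)O[C@H](c1cc(OC)c(O[Si](C)(C)C(C)(C)C)c(OC)c1)[C@@H](C)O2
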